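A direct plan would turn phloroglucinol into the hexasubstituted iodide A1 (tribenzylation, dibromination to A2, twofold CuBr/NaOMe methoxylation, iodination), would join A1, CO and the ring B ketone A3 by a Pd(dba)2/Xantphos-catalysed carbonylative α-arylation to the 1,3-diketone A4, and would end with hydrogenolysis to A5 and acid cyclodehydration at O1–C2. Its weakest steps would be the carbonylative coupling (two ortho benzyloxy groups would slow acyl transfer at palladium, so direct α-arylation and O-aroylation would compete), the twofold methoxylation of A2 (hydrodebromination would compete, and no skeletal bond would be gained), and the four-step decoration of ring A as a whole (length without added complexity).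

The route would rest on annulating ring A onto a preformed γ-pyrone that already is ring C and carries ring B. The array C5(OH)–C6(OMe)–C7(OH)–C8(OMe) is read as one ester carbon plus the symmetric three-carbon ketone MeOCH2–CO–CH2OMe. In a single operation a 2-(methylsulfanyl)-4-pyranone-3-carboxylate and 1,3-dimethoxyacetone would form C8–C8a by addition–elimination and C5–C6 by Claisen closure, and the benzenoid ring would appear with both phenols free and both methyl ethers in place. Ring A would thus need no halogenation, methoxylation, carbonylative coupling or protecting group, and the only protecting groups left would be two benzyl ethers on ring B.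

Key step: step 5

Remark: the locants O1 and C2 to C8a are those of the flavone numbering of the target and are used for the same atoms in all precursors; the benzoic acid, the β-keto ester, CS2 and 1,3-dimethoxyacetone used as starting materials are taken to be commercially available.

Step 1
Reactants: 1 3,5-dihydroxy-4-methoxybenzoic acid
Product: 3 3,5-bis(benzyloxy)-4-methoxybenzoic acid, via benzyl 3,5-bis(benzyloxy)-4-methoxybenzoate 2 (not isolated)
Conditions: BnBr (3.5 equiv), K2CO3 (4 equiv), DMF, 60 °C; then NaOH (aq), MeOH, 70 °C; then HCl (aq)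
Reagents that add atoms: benzyl bromide, BrCc1ccccc1; sodium hydroxide, [Na+].[OH-]
Why: Williamson etherification of both phenols together with O-alkylation of the carboxylate, followed in the same flask by saponification of the benzyl ester, which the aryl benzyl ethers should survive.

Step 2
Reactants: 3 3,5-bis(benzyloxy)-4-methoxybenzoic acid
Product: 4 3,5-bis(benzyloxy)-4-methoxybenzoyl chloride
Conditions: (COCl)2 (1.5 equiv), DMF (cat.), CH2Cl2, 0 °C → rt; evaporated, used crude
Reagents that add atoms: oxalyl chloride, O=C(Cl)C(=O)Cl
Why: Acid chloride formation through the Vilsmeier-type chloroiminium salt from DMF and oxalyl chloride, under conditions that should leave benzyl and methyl ethers untouched.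

Step 3
Reactants: 5 methyl 4-methoxy-3-oxobutanoate; 6 carbon disulfide (1.2 equiv)
Product: 8 methyl 2-[bis(methylsulfanyl)methylidene]-4-methoxy-3-oxobutanoate, via dipotassium ketene dithiolate 7 (not isolated)
Conditions: K2CO3 (2.5 equiv), DMF, 0 °C → rt; then MeI (2.3 equiv), 0 °C → rt
Reagents that add atoms: iodomethane, CI
Why: Ketene dithioacetal formation, in which the doubly activated methylene of the β-keto ester is deprotonated twice and adds to CS2 and the dithiolate 7 is S-methylated twice, while the less acidic CH2OMe group should stay untouched; the carbon of CS2 becomes C8a.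

Step 4
Reactants: 4 3,5-bis(benzyloxy)-4-methoxybenzoyl chloride (1.05 equiv); 8 methyl 2-[bis(methylsulfanyl)methylidene]-4-methoxy-3-oxobutanoate
Product: 10 methyl 6-[3,5-bis(benzyloxy)-4-methoxyphenyl]-5-methoxy-2-(methylsulfanyl)-4-oxo-4H-pyran-3-carboxylate, via lithium 1,3-diketonate 9 (not isolated)
Conditions: LiN(SiMe3)2 (2.2 equiv) added to 8 + 4, THF, −78 °C → rt, then 45 °C; aq. NH4Cl
Reagents that add atoms: none
Why: Claisen-type C-aroylation of the lithium enolate formed at the only enolisable position of 8 (the CH2OMe group), trapped as it forms because the base is added to the premixed partners, after which the oxygen of diketonate 9 should add to the bis(methylsulfanyl) carbon and methanethiolate be lost (6-endo-trig addition–elimination, as in the known closure of 2-hydroxyaryl β-oxo ketene dithioacetals to 2-(methylsulfanyl)chromones), which closes ring C at O1–C8a.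

Step 5
Reactants: 10 methyl 6-[3,5-bis(benzyloxy)-4-methoxyphenyl]-5-methoxy-2-(methylsulfanyl)-4-oxo-4H-pyran-3-carboxylate; 11 1,3-dimethoxypropan-2-one (1,3-dimethoxyacetone, 1.4 equiv)
Product: 13 2-[3,5-bis(benzyloxy)-4-methoxyphenyl]-5,7-dihydroxy-3,6,8-trimethoxy-4H-chromen-4-one, via C8a-alkylated pyranone 12 (not isolated)
Conditions: 11, LiN(SiMe3)2 (1.3 equiv), THF, −78 °C; then 10, −78 °C → rt; then LiN(SiMe3)2 (2.5 equiv), rt → 50 °C; 1 M HCl
Reagents that add atoms: none
Why: Proposed new method: the lithium enolate of 11 should add through carbon to C8a of 10, the one ring carbon that is β to both the C4 carbonyl and the ester, and the resulting β-keto ester enolate should expel methanethiolate to give 12 (addition–elimination at a push–pull ketene O,S-acetal); further base should then deprotonate the outer CH2OMe group of 12 so that C6 attacks the ester carbon C5, and loss of methoxide and enolisation should give ring A as its 5,7-diphenoxide. The closest known reaction types are the displacement of the sulfanyl group of 3-acyl-2-(methylsulfanyl)chromones and of acyclic β-oxo ketene dithioacetals by carbanions, and the base-induced Claisen closure of 2-(2-oxoalkyl)benzoates to naphthalene-1,3-diols. Ring A is closed by a 6-exo-trig attack of C6 on the ester carbonyl after the intermolecular C8–C8a bond formation, and ring C is kept. No stereocentre has to be controlled, since C8 of 12 is enolisable and ends as an sp2 carbon. The step needs C- and not O-attack of the enolate, attack at C8a and not at C2, and loss of thiolate and not of the ring oxygen: C2 is shielded by ring B and deactivated by the 3-methoxy group, the ester and the new side chain are held cis on the C4a=C8a bond, and a pyranone opened by loss of the ring oxygen would be expected to close again by attack of that oxygen on the same carbon, now with loss of thiolate. The two α-positions of 11 are equivalent, so no regiochemical question arises, and an aldol attack of C6 on the C4 carbonyl would give a strained bridged alkoxide that can revert.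

Step 6
Reactants: 13 2-[3,5-bis(benzyloxy)-4-methoxyphenyl]-5,7-dihydroxy-3,6,8-trimethoxy-4H-chromen-4-one
Product: 14 5,7,3',5'-tetrahydroxy-3,6,8,4'-tetramethoxyflavone (target)
Conditions: H2 (1 atm), Pd/C (10 wt% Pd), EtOAc–MeOH (1:1), rt
Reagents that add atoms: none
Why: Catalytic hydrogenolysis of the two aryl benzyl ethers, which should be faster than reduction of the tetrasubstituted, conjugated C2–C3 double bond and leaves the methyl ethers alone.

**Compound list**

1 | 3,5-dihydroxy-4-methoxybenzoic acid | COc1c(O)cc(C(=O)O)cc1O | starting material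
2 | benzyl 3,5-bis(benzyloxy)-4-methoxybenzoate | COc1c(OCc2ccccc2)cc(C(=O)OCc2ccccc2)cc1OCc1ccccc1 | intermediate
3 | 3,5-bis(benzyloxy)-4-methoxybenzoic acid | COc1c(OCc2ccccc2)cc(C(=O)O)cc1OCc1ccccc1 | intermediate
4 | 3,5-bis(benzyloxy)-4-methoxybenzoyl chloride | COc1c(OCc2ccccc2)cc(C(=O)Cl)cc1OCc1ccccc1 | intermediate
5 | methyl 4-methoxy-3-oxobutanoate | COCC(=O)CC(=O)OC | starting material
6 | carbon disulfide | S=C=S | starting material
7 | dipotassium 4-methoxy-2-(methoxycarbonyl)-3-oxobut-1-ene-1,1-bis(thiolate) | [K+].[K+].COCC(=O)C(C(=O)OC)=C([S-])[S-] | intermediate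
8 | methyl 2-[bis(methylsulfanyl)methylidene]-4-methoxy-3-oxobutanoate | COCC(=O)C(C(=O)OC)=C(SC)SC | intermediate
9 | lithium 1-[3,5-bis(benzyloxy)-4-methoxyphenyl]-2-methoxy-4-(methoxycarbonyl)-5,5-bis(methylsulfanyl)-3-oxopenta-1,4-dien-1-olate (chelated enolate, enolate oxygen cis to the neighbouring carbonyl) | [Li+].[O-]/C(c1cc(OCc2ccccc2)c(OC)c(OCc2ccccc2)c1)=C(/OC)C(=O)C(C(=O)OC)=C(SC)SC | intermediate
10 | methyl 6-[3,5-bis(benzyloxy)-4-methoxyphenyl]-5-methoxy-2-(methylsulfanyl)-4-oxo-4H-pyran-3-carboxylate | COC(=O)c1c(SC)oc(-c2cc(OCc3ccccc3)c(OC)c(OCc3ccccc3)c2)c(OC)c1=O | intermediate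
11 | 1,3-dimethoxypropan-2-one | COCC(=O)COC | starting material
12 | methyl 6-[3,5-bis(benzyloxy)-4-methoxyphenyl]-2-(1,3-dimethoxy-2-oxopropyl)-5-methoxy-4-oxo-4H-pyran-3-carboxylate (racemic, enolisable; present in the flask as its lithium enolate) | COCC(=O)C(OC)c1oc(-c2cc(OCc3ccccc3)c(OC)c(OCc3ccccc3)c2)c(OC)c(=O)c1C(=O)OC | intermediate
13 | 2-[3,5-bis(benzyloxy)-4-methoxyphenyl]-5,7-dihydroxy-3,6,8-trimethoxy-4H-chromen-4-one | COc1c(OCc2ccccc2)cc(-c2oc3c(OC)c(O)c(OC)c(O)c3c(=O)c2OC)cc1OCc1ccccc1 | intermediate
14 | 5,7,3',5'-tetrahydroxy-3,6,8,4'-tetramethoxyflavone (no stereocentre) | COc1c(O)cc(-c2oc3c(OC)c(O)c(OC)c(O)c3c(=O)c2OC)cc1O | target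

Total step count: 6. Longest linear sequence: 5 steps (steps 1, 2, 4, 5 and 6).

**Steps most likely to fail**

Step 5 (key step).
- What may go wrong: after attack at C8a the ring oxygen may leave instead of thiolate, and the opened chain may then close to a ring A that keeps the sulfanyl group. The second closure may also stall because the adduct is held as a delocalised, unreactive mono-anion, or it may go through the C7 enolate oxygen to a fused 2-pyranone.
- Fallback: the leaving group would be changed and the two bond formations separated, all by known chemistry, setting out from 10. Oxidation (mCPBA, 2.2 equiv, CH2Cl2, 0 °C) would give the sulfone methyl 6-[3,5-bis(benzyloxy)-4-methoxyphenyl]-5-methoxy-2-(methylsulfonyl)-4-oxo-4H-pyran-3-carboxylate F1, from which sulfinate should depart far faster than the ring oxygen, as in the known displacement of 2-sulfonyl groups of chromones by carbanions. The lithium enolate of 11 (THF, −78 °C) would then give 12, which would now be isolated. Closure under equilibrating conditions (NaOMe, MeOH, 65 °C), as for 2-(2-oxoalkyl)benzoates, would come back to the route at 13.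

Step 4.
- What may go wrong: O-aroylation or twofold aroylation of the enolate of 8, self-condensation of that enolate with the ketene dithioacetal of a second molecule, or closure of 9 at the ester instead of at the bis(methylsulfanyl) carbon.
- Fallback: the order of bond formation would be reversed, so that C2–C3 is made before the carbon of CS2 is introduced, setting out from 4 and 5. Acid chloride 4 would be converted (MeNHOMe·HCl, Et3N, CH2Cl2, 0 °C) into the Weinreb amide 3,5-bis(benzyloxy)-N,4-dimethoxy-N-methylbenzamide F2. This would acylate the dianion of 5 (NaH then n-BuLi, THF, 0 °C; F2, −78 °C → 0 °C) at its γ-carbon to give methyl 5-[3,5-bis(benzyloxy)-4-methoxyphenyl]-4-methoxy-3,5-dioxopentanoate F3. K2CO3, CS2 and MeI in DMF would then build the ketene dithioacetal at C4a, the only carbon of F3 with two acidic hydrogens, to give methyl 5-[3,5-bis(benzyloxy)-4-methoxyphenyl]-2-[bis(methylsulfanyl)methylidene]-4-methoxy-3,5-dioxopentanoate F4, the conjugate acid of 9. Warming (K2CO3, DMF, 60 °C) would close it with loss of methanethiol and come back to the route at 10.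

Step 6.
- What may go wrong: poisoning of Pd/C by traces of sulfur carried over from step 5, or saturation of the C2–C3 double bond when the reaction is forced.
- Fallback: the benzyl ethers of 13 would be cleaved without metal or hydrogen by a Lewis acid in the presence of a cation scavenger (BCl3, 4 equiv, pentamethylbenzene, 6 equiv, CH2Cl2, −78 °C), which should spare the methyl ethers at that temperature and would lead from 13 directly to 14; this fallback would make no new compound (F0).

**Further compounds**

F1 | step 5 | methyl 6-[3,5-bis(benzyloxy)-4-methoxyphenyl]-5-methoxy-2-(methylsulfonyl)-4-oxo-4H-pyran-3-carboxylate | COC(=O)c1c(S(C)(=O)=O)oc(-c2cc(OCc3ccccc3)c(OC)c(OCc3ccccc3)c2)c(OC)c1=O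
F2 | step 4 | 3,5-bis(benzyloxy)-N,4-dimethoxy-N-methylbenzamide | CON(C)C(=O)c1cc(OCc2ccccc2)c(OC)c(OCc2ccccc2)c1
F3 | step 4 | methyl 5-[3,5-bis(benzyloxy)-4-methoxyphenyl]-4-methoxy-3,5-dioxopentanoate (racemic, enolisable) | COC(=O)CC(=O)C(OC)C(=O)c1cc(OCc2ccccc2)c(OC)c(OCc2ccccc2)c1
F4 | step 4 | methyl 5-[3,5-bis(benzyloxy)-4-methoxyphenyl]-2-[bis(methylsulfanyl)methylidene]-4-methoxy-3,5-dioxopentanoate (racemic, enolisable) | COC(=O)C(=C(SC)SC)C(=O)C(OC)C(=O)c1cc(OCc2ccccc2)c(OC)c(OCc2ccccc2)c1
F0 | step 6 | none | none
A1 | direct plan | 1,3,5-tris(benzyloxy)-2-iodo-4,6-dimethoxybenzene | COc1c(OCc2ccccc2)c(I)c(OCc2ccccc2)c(OC)c1OCc1ccccc1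
A2 | direct plan | 1,3,5-tris(benzyloxy)-2,4-dibromobenzene | Brc1c(OCc2ccccc2)cc(OCc2ccccc2)c(Br)c1OCc1ccccc1
A3 | direct plan | 1-[3,5-bis(benzyloxy)-4-methoxyphenyl]-2-methoxyethan-1-one | COCC(=O)c1cc(OCc2ccccc2)c(OC)c(OCc2ccccc2)c1
A4 | direct plan | 3-[3,5-bis(benzyloxy)-4-methoxyphenyl]-2-methoxy-1-[2,4,6-tris(benzyloxy)-3,5-dimethoxyphenyl]propane-1,3-dione (racemic, enolisable) | COC(C(=O)c1c(OCc2ccccc2)c(OC)c(OCc2ccccc2)c(OC)c1OCc1ccccc1)C(=O)c1cc(OCc2ccccc2)c(OC)c(OCc2ccccc2)c1
A5 | direct plan | 1-(3,5-dihydroxy-4-methoxyphenyl)-2-methoxy-3-(2,4,6-trihydroxy-3,5-dimethoxyphenyl)propane-1,3-dione (racemic, enolisable) | COC(C(=O)c1c(O)c(OC)c(O)c(OC)c1O)C(=O)c1cc(O)c(OC)c(O)c1
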